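**Retrosynthetic overview**

1. The lactone bridge (O-6–C-7) of the 6-oxabicyclo[3.2.1]octane-7,8-dione is closed last: a Chan 1,2-acyl shift in an α-(isobutyryloxy)cyclohexanone builds the fully substituted C-5 (O and isobutyryl on one carbon), and its alkoxide attacks the axial C-1 ester.
2. The carbocycle (C-1, C-2, C-3, C-4, C-5, C-8) is made before that, in one radical annulation that forms C-8–C-5 and C-3–C-4: an acyl radical at C-8 adds to 2-methylprop-1-en-1-yl 2-methylpropanoate, and the tertiary radical at C-4 closes 6-exo onto an enal carbon, the later C-3.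
3. Feature that allows this: in the six-membered ring the ketone carbon C-8 is followed by the O-bearing C-5, the gem-dimethyl C-4 and the methine C-3. C-4, C-5, O-6 and the isobutyryl group are therefore the enol isobutyrate of isobutyraldehyde, whose CH–O end accepts the acyl radical and whose Me2C end becomes a tertiary radical placed for 6-exo closure on C-3.
4. The radical precursor is an acyclic Se-phenyl selenoester whose quaternary carbon (C-1) comes from asymmetric phase-transfer alkylation of a mixed malonate; the C-3 prenyl group is completed by a Wittig reaction on the aldehyde left by the ring closure.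
5. Ring order: cyclohexanone (step 10), then γ-lactone (step 12).

Key step: step 10

Assumption: the sense of induction of the phase-transfer alkylation in step 5 is taken as drawn; the enantiomer of the catalyst that gives (S)-9 is the one to be used.

**Route**

Step 1
Reactants: 1 (E)-4,4-dimethoxybut-2-enal
Product: 2 (E)-4,4-dimethoxybut-2-en-1-ol
Conditions: NaBH4, MeOH, 0 °C
Reagents that add atoms: none
Why: Hydride 1,2-reduction of the enal should give the allylic alcohol and leave the acetal and the E-alkene untouched.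

Step 2
Reactants: 2 (E)-4,4-dimethoxybut-2-en-1-ol
Product: 3 (E)-4-bromo-1,1-dimethoxybut-2-ene
Conditions: CBr4, PPh3, CH2Cl2, 0 °C
Reagents that add atoms: carbon tetrabromide, BrC(Br)(Br)Br
Why: The Appel reaction replaces the primary allylic hydroxyl by bromide under non-acidic conditions that the acetal tolerates.

Step 3
Reactants: 4 3-tert-butoxy-3-oxopropanoic acid, 5 2,2-diphenylethanol
Product: 6 1-tert-butyl 3-(2,2-diphenylethyl) propanedioate
Conditions: DCC, DMAP (cat.), CH2Cl2, 0 °C to rt
Reagents that add atoms: none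
Why: Steglich esterification joins the half-ester and the primary alcohol without touching the tert-butyl ester.

Step 4
Reactants: 6 1-tert-butyl 3-(2,2-diphenylethyl) propanedioate, 3 (E)-4-bromo-1,1-dimethoxybut-2-ene
Product: 7 1-tert-butyl 3-(2,2-diphenylethyl) 2-[(E)-4,4-dimethoxybut-2-en-1-yl]propanedioate
Conditions: NaH, THF–DMF, 0 °C to rt (6 in slight excess)
Reagents that add atoms: none
Why: Malonate alkylation (SN2 of the sodium enolate on the primary allylic bromide) should give the mono-alkylated diester.

Step 5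
Reactants: 7 1-tert-butyl 3-(2,2-diphenylethyl) 2-[(E)-4,4-dimethoxybut-2-en-1-yl]propanedioate, 8 1-bromo-3-methylbut-2-ene
Product: 9 1-tert-butyl 3-(2,2-diphenylethyl) (S)-2-[(E)-4,4-dimethoxybut-2-en-1-yl]-2-(3-methylbut-2-en-1-yl)propanedioate
Conditions: (S,S)-3,4,5-trifluorophenyl-NAS bromide (5 mol %), 50% aq. KOH, toluene, −40 °C
Reagents that add atoms: none
Why: Asymmetric phase-transfer alkylation of an α-substituted mixed malonate should set the quaternary stereocenter, because the two unlike ester groups fix the enolate in a tight ion pair with the chiral ammonium ion, which shields one face from the allylic bromide.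

Step 6
Reactants: 9 1-tert-butyl 3-(2,2-diphenylethyl) (S)-2-[(E)-4,4-dimethoxybut-2-en-1-yl]-2-(3-methylbut-2-en-1-yl)propanedioate
Product: 10 (S)-2-(tert-butoxycarbonyl)-2-[(E)-4,4-dimethoxybut-2-en-1-yl]-5-methylhex-4-enoic acid
Conditions: 1 M KOH, MeOH–H2O, 40 °C; then cold 1 M HCl to pH 4
Reagents that add atoms: potassium hydroxide, [K+].[OH-]
Why: Saponification should be selective for the primary 2,2-diphenylethyl ester because the tert-butyl ester resists hydroxide, and the quaternary centre cannot epimerize.

Step 7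
Reactants: 10 (S)-2-(tert-butoxycarbonyl)-2-[(E)-4,4-dimethoxybut-2-en-1-yl]-5-methylhex-4-enoic acid
Product: 11 tert-butyl (R)-2-[(E)-4,4-dimethoxybut-2-en-1-yl]-5-methyl-2-[(phenylselanyl)carbonyl]hex-4-enoate
Conditions: N-(phenylselanyl)phthalimide, PBu3, CH2Cl2, 0 °C to rt
Reagents that add atoms: N-(phenylselanyl)phthalimide, O=C1c2ccccc2C(=O)N1[Se]c1ccccc1
Why: Selenoester formation through the acyloxyphosphonium salt is neutral and should keep the acetal and both alkenes (the descriptor changes only because Se outranks O).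

Step 8
Reactants: 11 tert-butyl (R)-2-[(E)-4,4-dimethoxybut-2-en-1-yl]-5-methyl-2-[(phenylselanyl)carbonyl]hex-4-enoate
Product: 12 tert-butyl (R)-5-methyl-2-[(E)-4-oxobut-2-en-1-yl]-2-[(phenylselanyl)carbonyl]hex-4-enoate
Conditions: pyridinium p-toluenesulfonate (cat.), acetone–H2O, 40 °C
Reagents that add atoms: water, O
Why: Mild acid-catalysed acetal hydrolysis frees the E-enal, while the selenoester and the tert-butyl ester are stable to this weak acid.

Step 9
Reactants: 13 2-methylpropanal, 14 2-methylpropanoic anhydride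
Product: 15 2-methylprop-1-en-1-yl 2-methylpropanoate
Conditions: Et3N, DMAP (cat.), 80 °C
Reagents that add atoms: none
Why: O-Acylation of the enol form of the α-branched aldehyde (enol ester formation) gives the only possible enol ester, which has no E/Z isomers.

Step 10
Reactants: 12 tert-butyl (R)-5-methyl-2-[(E)-4-oxobut-2-en-1-yl]-2-[(phenylselanyl)carbonyl]hex-4-enoate, 15 2-methylprop-1-en-1-yl 2-methylpropanoate
Product: 18 tert-butyl (1R,5S)-4,4-dimethyl-1-(3-methylbut-2-en-1-yl)-3-[(2-methylpropanoyl)oxy]-2-oxo-5-(2-oxoethyl)cyclohexane-1-carboxylate (both C-3 epimers), via acyl radical 16 (not isolated), via tertiary alkyl radical 17 (not isolated)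
Conditions: (Me3Si)3SiH (slow addition), Et3B, air, 15 (20 equiv) in toluene, −30 °C
Reagents that add atoms: none
Why: The silyl radical abstracts the phenylselanyl group of 12 to give acyl radical 16, which has only 4-exo or 5-endo paths to its own alkenes and therefore adds to the CH–O terminus of enol ester 15 to give the tertiary β-acyloxy radical 17; 17 closes the carbocycle by conjugate addition to the enal, and the α-formyl radical takes hydrogen from the silane and carries the chain. The closest known reaction types are acyl-radical addition–cyclization cascades started from Se-phenyl selenoesters (radical annulation), the radical-chain hydroacylation of enol esters and the intramolecular Giese reaction. One ring is closed, the cyclohexanone, in the 6-exo-trig mode; the lactone is left for step 12. C-5 is set relative to the quaternary C-1 by a chair transition state that places the enal arm and the C-1 prenyl group equatorial and the C-1 ester axial, while C-3 forms as both epimers, which does no harm because it is enolized in step 12. The step needs attack of 16 at the less substituted alkene carbon of 15 (secured by sterics and by the tertiary radical that results), closure of 17 onto the electron-poor enal and not onto the prenyl alkene (secured by the nucleophilic character of the tertiary radical), and trapping of 16 before it loses CO (secured by the large excess of 15 and the low temperature).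

Step 11
Reactants: 18 tert-butyl (1R,5S)-4,4-dimethyl-1-(3-methylbut-2-en-1-yl)-3-[(2-methylpropanoyl)oxy]-2-oxo-5-(2-oxoethyl)cyclohexane-1-carboxylate, 19 triphenyl(propan-2-yl)phosphonium iodide
Product: 20 tert-butyl (1R,5R)-4,4-dimethyl-1,5-bis(3-methylbut-2-en-1-yl)-3-[(2-methylpropanoyl)oxy]-2-oxocyclohexane-1-carboxylate (both C-3 epimers)
Conditions: n-BuLi, THF, −78 °C to 0 °C
Reagents that add atoms: none
Why: Wittig olefination with the non-stabilized isopropylidene ylide is far faster at the unhindered aldehyde than at the flanked ketone, and the low temperature limits enolization of the α-acyloxy ketone.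

Step 12
Reactants: 20 tert-butyl (1R,5R)-4,4-dimethyl-1,5-bis(3-methylbut-2-en-1-yl)-3-[(2-methylpropanoyl)oxy]-2-oxocyclohexane-1-carboxylate
Product: 22 (1R,3R,5R)-4,4-dimethyl-1,3-bis(3-methylbut-2-en-1-yl)-5-(2-methylpropanoyl)-6-oxabicyclo[3.2.1]octane-7,8-dione (CNP0231965.1), via hydroxy diketone 21 (not isolated)
Conditions: LiN(SiMe3)2, THF, −78 °C to rt; then AcOH
Reagents that add atoms: none
Why: The Chan rearrangement (1,2 O-to-C acyl shift of the ketone enolate through an oxirane alkoxide, C-3 being the only enolizable ketone position) creates the carbinol carbon bearing isobutyryl, and only the alkoxide cis to the axial C-1 ester can displace tert-butoxide to close the γ-lactone, so the bridgehead configuration is fixed by the ring while the reversible acyl shift should drain the other epimer.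

**Compound list**

1 | (E)-4,4-dimethoxybut-2-enal | COC(OC)/C=C/C=O | starting material
2 | (E)-4,4-dimethoxybut-2-en-1-ol | COC(OC)/C=C/CO | intermediate
3 | (E)-4-bromo-1,1-dimethoxybut-2-ene | COC(OC)/C=C/CBr | intermediate
4 | 3-tert-butoxy-3-oxopropanoic acid | CC(C)(C)OC(=O)CC(=O)O | starting material
5 | 2,2-diphenylethanol | OCC(c1ccccc1)c1ccccc1 | starting material
6 | 1-tert-butyl 3-(2,2-diphenylethyl) propanedioate | CC(C)(C)OC(=O)CC(=O)OCC(c1ccccc1)c1ccccc1 | intermediate
7 | 1-tert-butyl 3-(2,2-diphenylethyl) 2-[(E)-4,4-dimethoxybut-2-en-1-yl]propanedioate | COC(OC)/C=C/CC(C(=O)OC(C)(C)C)C(=O)OCC(c1ccccc1)c1ccccc1 | intermediate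
8 | 1-bromo-3-methylbut-2-ene | CC(C)=CCBr | starting material
9 | 1-tert-butyl 3-(2,2-diphenylethyl) (S)-2-[(E)-4,4-dimethoxybut-2-en-1-yl]-2-(3-methylbut-2-en-1-yl)propanedioate | COC(OC)/C=C/C[C@@](C(=O)OCC(c1ccccc1)c1ccccc1)(CC=C(C)C)C(=O)OC(C)(C)C | intermediate
10 | (S)-2-(tert-butoxycarbonyl)-2-[(E)-4,4-dimethoxybut-2-en-1-yl]-5-methylhex-4-enoic acid | COC(OC)/C=C/C[C@@](C(=O)O)(CC=C(C)C)C(=O)OC(C)(C)C | intermediate
11 | tert-butyl (R)-2-[(E)-4,4-dimethoxybut-2-en-1-yl]-5-methyl-2-[(phenylselanyl)carbonyl]hex-4-enoate | COC(OC)/C=C/C[C@@](C(=O)[Se]c1ccccc1)(CC=C(C)C)C(=O)OC(C)(C)C | intermediate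
12 | tert-butyl (R)-5-methyl-2-[(E)-4-oxobut-2-en-1-yl]-2-[(phenylselanyl)carbonyl]hex-4-enoate | O=C/C=C/C[C@@](C(=O)[Se]c1ccccc1)(CC=C(C)C)C(=O)OC(C)(C)C | intermediate
13 | 2-methylpropanal | CC(C)C=O | starting material
14 | 2-methylpropanoic anhydride | CC(C)C(=O)OC(=O)C(C)C | starting material
15 | 2-methylprop-1-en-1-yl 2-methylpropanoate | CC(C)C(=O)OC=C(C)C | intermediate
16 | acyl radical from 12 (radical at the former selenoester carbon) | O=C/C=C/C[C@@]([C]=O)(CC=C(C)C)C(=O)OC(C)(C)C | intermediate
17 | tertiary alkyl radical, adduct of 16 and 15 (radical at the Me2C carbon) | O=C/C=C/C[C@@](C(=O)C(OC(=O)C(C)C)[C](C)C)(CC=C(C)C)C(=O)OC(C)(C)C | intermediate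
18 | tert-butyl (1R,5S)-4,4-dimethyl-1-(3-methylbut-2-en-1-yl)-3-[(2-methylpropanoyl)oxy]-2-oxo-5-(2-oxoethyl)cyclohexane-1-carboxylate (both C-3 epimers) | O=CC[C@@H]1C[C@@](CC=C(C)C)(C(=O)OC(C)(C)C)C(=O)C(OC(=O)C(C)C)C1(C)C | intermediate
19 | triphenyl(propan-2-yl)phosphonium iodide | CC(C)[P+](c1ccccc1)(c1ccccc1)c1ccccc1.[I-] | starting material
20 | tert-butyl (1R,5R)-4,4-dimethyl-1,5-bis(3-methylbut-2-en-1-yl)-3-[(2-methylpropanoyl)oxy]-2-oxocyclohexane-1-carboxylate (both C-3 epimers) | CC(C)=CC[C@@H]1C[C@@](CC=C(C)C)(C(=O)OC(C)(C)C)C(=O)C(OC(=O)C(C)C)C1(C)C | intermediate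
21 | tert-butyl (1R,3R,5R)-3-hydroxy-4,4-dimethyl-1,5-bis(3-methylbut-2-en-1-yl)-3-(2-methylpropanoyl)-2-oxocyclohexane-1-carboxylate | CC(C)=CC[C@@H]1C[C@@](CC=C(C)C)(C(=O)OC(C)(C)C)C(=O)[C@](O)(C(=O)C(C)C)C1(C)C | intermediate
22 | (1R,3R,5R)-4,4-dimethyl-1,3-bis(3-methylbut-2-en-1-yl)-5-(2-methylpropanoyl)-6-oxabicyclo[3.2.1]octane-7,8-dione | CC(C)=CC[C@@H]1C[C@@]2(CC=C(C)C)C(=O)O[C@](C(=O)C(C)C)(C2=O)C1(C)C | target

**Step count and risks**

Total step count: 12. Longest linear sequence: 10 steps (steps 1, 2, 4, 5, 6, 7, 8, 10, 11, 12).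

Step 10 (key step). What may go wrong: loss of carbon monoxide from acyl radical 16 before it is trapped (the quaternary, ester-bearing neighbour favours this), sluggish intermolecular addition to the trisubstituted enol ester, and incomplete facial control at C-5 in the monocyclic ring closure. The fallback makes the two bonds one after the other; it sets out from acid 10 and comes back at 20. Acid 10 is converted with 1-chloro-N,N,2-trimethylprop-1-en-1-amine into the acid chloride F1, and Stille acylation with tributyl(2-methylprop-2-en-1-yl)stannane and PdCl2(PPh3)2 gives the methallyl ketone F2. Acetal hydrolysis as in step 8 gives the enal F3. Hydrogen-atom-transfer-initiated reductive cyclization (Fe(acac)3, PhSiH3, EtOH–ethylene glycol; the 1,1-disubstituted alkene should react before the prenyl group) generates the same kind of tertiary radical and should close the ring 6-exo to the keto aldehyde F4. Wittig olefination as in step 11 gives the diprenyl ketone F5; enolate hydroxylation (KN(SiMe3)2, then 3-phenyl-2-(phenylsulfonyl)oxaziridine) gives the α-hydroxy ketone F6; acylation with 2-methylpropanoyl chloride, pyridine and DMAP gives 20.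

Step 12. What may go wrong: enolization of the isobutyrate instead of the ring ketone followed by aldol closure, acyloin-type ring contraction of the tertiary alkoxide, or slow displacement of tert-butoxide by the hindered alkoxide. The fallback brings in the isobutyryl group as an acyl anion instead of by an acyl shift; it sets out from 20 and comes back at 22. Methanolysis of 20 (K2CO3, MeOH) gives the α-hydroxy ketone F6, and oxidation with the periodinane DMP gives the non-enolizable 1,2-dione F7. N-Heterocyclic-carbene-catalysed crossed benzoin addition of 13 (triazolium precatalyst, DBU, THF) is reversible at both ketones, but only the adduct at C-3 with oxygen cis to the ester (the alkoxide of 21) can lactonize, which should drain the mixture to 22.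

Step 5. What may go wrong: low enantioselectivity in the alkylation of the bulky α-substituted enolate. The fallback uses resolution instead of asymmetric catalysis; it sets out from 7 and comes back at 10. Alkylation of 7 with 8 under achiral phase-transfer conditions (Bu4NBr, KOH, toluene) gives the racemic diester F8, and saponification as in step 6 gives the racemic acid F9. Crystallization with 1-phenylethylamine (one enantiomer, whichever forms the less soluble salt with the (S)-acid) gives the diastereomerically pure ammonium carboxylate F10, and acidification returns 10.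

**Further compounds**

F1 | step 10 | tert-butyl (R)-2-(chlorocarbonyl)-2-[(E)-4,4-dimethoxybut-2-en-1-yl]-5-methylhex-4-enoate | COC(OC)/C=C/C[C@@](C(=O)Cl)(CC=C(C)C)C(=O)OC(C)(C)C
F2 | step 10 | tert-butyl (S)-2-[(E)-4,4-dimethoxybut-2-en-1-yl]-5-methyl-2-(3-methylbut-3-enoyl)hex-4-enoate | COC(OC)/C=C/C[C@@](C(=O)CC(C)=C)(CC=C(C)C)C(=O)OC(C)(C)C
F3 | step 10 | tert-butyl (S)-5-methyl-2-(3-methylbut-3-enoyl)-2-[(E)-4-oxobut-2-en-1-yl]hex-4-enoate | O=C/C=C/C[C@@](C(=O)CC(C)=C)(CC=C(C)C)C(=O)OC(C)(C)C
F4 | step 10 | tert-butyl (1R,5S)-4,4-dimethyl-1-(3-methylbut-2-en-1-yl)-2-oxo-5-(2-oxoethyl)cyclohexane-1-carboxylate | O=CC[C@@H]1C[C@@](CC=C(C)C)(C(=O)OC(C)(C)C)C(=O)CC1(C)C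
F5 | step 10 | tert-butyl (1R,5R)-4,4-dimethyl-1,5-bis(3-methylbut-2-en-1-yl)-2-oxocyclohexane-1-carboxylate | CC(C)=CC[C@@H]1C[C@@](CC=C(C)C)(C(=O)OC(C)(C)C)C(=O)CC1(C)C
F6 | step 10 | tert-butyl (1R,5R)-3-hydroxy-4,4-dimethyl-1,5-bis(3-methylbut-2-en-1-yl)-2-oxocyclohexane-1-carboxylate (both C-3 epimers) | CC(C)=CC[C@@H]1C[C@@](CC=C(C)C)(C(=O)OC(C)(C)C)C(=O)C(O)C1(C)C
F7 | step 12 | tert-butyl (1R,5R)-4,4-dimethyl-1,5-bis(3-methylbut-2-en-1-yl)-2,3-dioxocyclohexane-1-carboxylate | CC(C)=CC[C@@H]1C[C@@](CC=C(C)C)(C(=O)OC(C)(C)C)C(=O)C(=O)C1(C)C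
F8 | step 5 | racemic 1-tert-butyl 3-(2,2-diphenylethyl) 2-[(E)-4,4-dimethoxybut-2-en-1-yl]-2-(3-methylbut-2-en-1-yl)propanedioate | COC(OC)/C=C/CC(C(=O)OCC(c1ccccc1)c1ccccc1)(CC=C(C)C)C(=O)OC(C)(C)C
F9 | step 5 | racemic 2-(tert-butoxycarbonyl)-2-[(E)-4,4-dimethoxybut-2-en-1-yl]-5-methylhex-4-enoic acid | COC(OC)/C=C/CC(C(=O)O)(CC=C(C)C)C(=O)OC(C)(C)C
F10 | step 5 | 1-phenylethylammonium (S)-2-(tert-butoxycarbonyl)-2-[(E)-4,4-dimethoxybut-2-en-1-yl]-5-methylhex-4-enoate (the cation, a single enantiomer, is drawn without its configuration) | COC(OC)/C=C/C[C@@](C(=O)[O-])(CC=C(C)C)C(=O)OC(C)(C)C.CC([NH3+])c1ccccc1
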